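**Plan**

1. Ring numbering used here: quinone C1(=O), C2(OAc), C3(aryl), C4(=O), C5(H), C6(aryl), with aryl = 4-hydroxyphenyl. The target has no stereocentre, so only the placement of three oxygens and two aryl groups has to be controlled.
2. The retrosynthesis cuts, in this order: the two phenolic tert-butyl ethers and the C2 O-acetyl bond; the C1/C4 quinone level (back to a 1-methoxy-2,4-dihydroxybenzene); the ring bond C5–C6, which opens the carbocycle to a 1,3,5-triketone stored as a fully substituted 4-pyranone; the two aryl–pyranone bonds; two C–Br bonds and one O–CH3 bond, back to allomaltol.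
3. Enabling feature: C2 and C4 carry oxygen in a 1,3-relation, C5 is a bare CH and C6 carries an aryl group. This is the imprint of a chain aryl–CO–C–CO–C–CO–CH3 whose methyl carbon (C5) has condensed with its aryl ketone carbon (C6); the C1 oxygen is an α-alkoxy group of that chain and is the 5-hydroxyl of allomaltol.
4. Forward: the two outer benzene rings and the pyranone ring are bought. Bromination at C6, O-methylation and bromination at C3 of allomaltol, then a twofold Suzuki coupling, give the pyranone. Hydroxide then turns the pyranone ring into the central benzene ring (ring opening, aldol closure of C5–C6, aromatisation), the only ring made in the route.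
5. Oxidative demethylation gives the hydroxyquinone, acetylation caps the C2 oxygen, and acid removes the tert-butyl groups.
6. Stereochemistry: none to set; the sp3 centres that appear in the key step vanish on aromatisation.

Key step: step 5

Remark: allomaltol and 4-tert-butoxyphenylboronic acid are taken as purchasable; pyranone positions are numbered with the methyl-bearing carbon as C2, and the carbocycle keeps the target numbering given above.

**Route**

Step 1
Reactants: 1 allomaltol (5-hydroxy-2-methyl-4H-pyran-4-one)
Product: 2 6-bromo-5-hydroxy-2-methyl-4H-pyran-4-one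
Conditions: NBS (1.05 equiv), MeCN, 0 °C → rt, dark
Reagents that add atoms: N-bromosuccinimide, O=C1CCC(=O)N1Br
Why: Electrophilic bromination of an enol; the free 5-hydroxyl makes C6 (its enol β-carbon) the most nucleophilic ring position, as in the bromination of kojic acid, so monobromination should occur there only.

Step 2
Reactants: 2 6-bromo-5-hydroxy-2-methyl-4H-pyran-4-one
Product: 3 6-bromo-5-methoxy-2-methyl-4H-pyran-4-one
Conditions: MeI, K2CO3, acetone, 50 °C
Reagents that add atoms: iodomethane, CI
Why: Williamson O-alkylation (SN2) of the acidic enolic hydroxyl; the mild carbonate base should leave the vinylogous acyl bromide at C6 untouched.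

Step 3
Reactants: 3 6-bromo-5-methoxy-2-methyl-4H-pyran-4-one
Product: 4 3,6-dibromo-5-methoxy-2-methyl-4H-pyran-4-one
Conditions: Br2 (1.1 equiv), NaOAc, AcOH, rt → 50 °C, dark
Reagents that add atoms: bromine, BrBr
Why: Electrophilic α-halogenation of the vinylogous ester; C3 is the only ring C–H left and is activated by the ring oxygen through C2=C3, as in the 3-bromination of 2,6-dimethyl-4-pyranone, and ionic conditions in the dark disfavour radical attack on the methyl group.

Step 4
Reactants: 4 3,6-dibromo-5-methoxy-2-methyl-4H-pyran-4-one; 5 4-tert-butoxyphenylboronic acid (2.6 equiv)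
Product: 6 3,6-bis(4-tert-butoxyphenyl)-5-methoxy-2-methyl-4H-pyran-4-one
Conditions: PdCl2(dppf) (5 mol %; dppf = 1,1'-bis(diphenylphosphino)ferrocene), K3PO4, 1,4-dioxane/H2O (10:1), 90 °C, Ar
Reagents that add atoms: none
Why: Twofold Suzuki–Miyaura coupling; both C–Br bonds sit on an electron-poor pyranone (C6 a vinylogous acyl bromide, C3 an α-bromoenone) and should add readily to zerovalent palladium, as in couplings of 3,5-dibromo-2,6-dimethyl-4-pyranone.

Step 5
Reactants: 6 3,6-bis(4-tert-butoxyphenyl)-5-methoxy-2-methyl-4H-pyran-4-one
Product: 9 3,6-bis(4-tert-butoxyphenyl)-1-methoxybenzene-2,4-diol, via ring-opened triketone 7 (not isolated), via cyclic aldol adduct 8 (not isolated)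
Conditions: KOH (aq., 10 equiv), 1,4-dioxane/H2O, 90 °C, degassed, Ar; then AcOH to pH 5, 0 °C
Reagents that add atoms: potassium hydroxide, [K+].[OH-] (its oxygen can end up as the C4 hydroxyl oxygen)
Why: Hydroxide adds in conjugate fashion to C2 or C6 of the pyranone (both sites lead to the same product) and the hemiketal opens to triketone 7, held as its enolates; the methyl ketone enolate (the carbon that becomes C5) then attacks the aryl ketone carbonyl (the carbon that becomes C6) to give aldol 8, which loses water by E1cB and enolises twice to the benzene ring, so the net change is an isomerisation driven by aromatisation. The closest known reaction type is the base-induced conversion of 2,6-dimethyl-4-pyranone through heptane-2,4,6-trione into orcinol, together with the analogous closure of 1-aryl-1,3,5-triketones to 5-arylresorcinols, that is, the polyketide-type aldol aromatisation of a 1,3,5-triketone. The six-membered carbocycle is closed in a 6-(enolendo)-exo-trig aldol mode. No stereocentre remains, because the sp3 centres of 7 and 8 are erased on aromatisation. The step needs C–C closure to win over retro-Claisen cleavage and needs a single regiochemical outcome: only the methyl carbon/aryl ketone pairing can close a six-membered ring (every other carbanion/carbonyl pair would close a four-membered ring), the α-methoxy group raises the electrophilicity of the aryl ketone, and the substitution pattern of the pyranone fixes the product as the 1-methoxy-2,4-diol with aryl groups on C3 and C6. Exclusion of oxygen should keep the electron-rich phenolate from autoxidising.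

Step 6
Reactants: 9 3,6-bis(4-tert-butoxyphenyl)-1-methoxybenzene-2,4-diol
Product: 10 3,6-bis(4-tert-butoxyphenyl)-2-hydroxy-1,4-benzoquinone
Conditions: PhI(OAc)2 (1.1 equiv), MeCN/H2O (4:1), 0 °C
Reagents that add atoms: water, O
Why: Oxidative demethylation of a 4-methoxyphenol by a hypervalent (trivalent) iodine reagent: two-electron oxidation of the C4 phenol gives the C1 oxocarbenium ion, water adds and methanol leaves to give the para-quinone, while the C2 hydroxyl is kept as a vinylogous acid (oxidation through the C2 phenol would give the ortho-quinone tautomer of the same product).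

Step 7
Reactants: 10 3,6-bis(4-tert-butoxyphenyl)-2-hydroxy-1,4-benzoquinone
Product: 11 2-acetoxy-3,6-bis(4-tert-butoxyphenyl)-1,4-benzoquinone
Conditions: Ac2O (1.5 equiv), Et3N (1.5 equiv), CH2Cl2, 0 °C
Reagents that add atoms: acetic anhydride, CC(=O)OC(C)=O
Why: O-Acylation of the hydroxyquinone (a vinylogous carboxylic acid) as its triethylammonium salt; it is the only free hydroxyl, and the para-quinone enol acetate is the preferred acyl position of the ambident anion.

Step 8
Reactants: 11 2-acetoxy-3,6-bis(4-tert-butoxyphenyl)-1,4-benzoquinone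
Product: 12 neonambiquinone A (2-acetoxy-3,6-bis(4-hydroxyphenyl)-1,4-benzoquinone)
Conditions: TFA/CH2Cl2 (1:3), 0 °C → rt, Ar sweep; evaporate, no aqueous work-up
Reagents that add atoms: none
Why: Acidolysis (E1) of the aryl tert-butyl ethers with loss of isobutene; the anhydrous, non-nucleophilic acid should spare the enol acetate, which is a vinylogous anhydride and would not survive basic or nucleophilic deprotection.

**Compound list**

1 | allomaltol, 5-hydroxy-2-methyl-4H-pyran-4-one | Cc1cc(=O)c(O)co1 | starting material
2 | 6-bromo-5-hydroxy-2-methyl-4H-pyran-4-one | Cc1cc(=O)c(O)c(Br)o1 | intermediate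
3 | 6-bromo-5-methoxy-2-methyl-4H-pyran-4-one | Cc1cc(=O)c(OC)c(Br)o1 | intermediate
4 | 3,6-dibromo-5-methoxy-2-methyl-4H-pyran-4-one | Cc1c(Br)c(=O)c(OC)c(Br)o1 | intermediate
5 | 4-tert-butoxyphenylboronic acid | CC(C)(C)Oc1ccc(cc1)B(O)O | starting material
6 | 3,6-bis(4-tert-butoxyphenyl)-5-methoxy-2-methyl-4H-pyran-4-one | Cc1oc(-c2ccc(OC(C)(C)C)cc2)c(OC)c(=O)c1-c1ccc(OC(C)(C)C)cc1 | intermediate
7 | 1,4-bis(4-tert-butoxyphenyl)-2-methoxyhexane-1,3,5-trione (present as its potassium enolates; not isolated) | CC(=O)C(c1ccc(OC(C)(C)C)cc1)C(=O)C(OC)C(=O)c1ccc(OC(C)(C)C)cc1 | intermediate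
8 | 2,5-bis(4-tert-butoxyphenyl)-5-hydroxy-4-methoxycyclohexane-1,3-dione (mixture of diastereomers and enol forms; not isolated) | COC1C(=O)C(c2ccc(OC(C)(C)C)cc2)C(=O)CC1(O)c1ccc(OC(C)(C)C)cc1 | intermediate
9 | 3,6-bis(4-tert-butoxyphenyl)-1-methoxybenzene-2,4-diol (systematic locants: 2,5-bis(4-tert-butoxyphenyl)-4-methoxybenzene-1,3-diol) | COc1c(O)c(-c2ccc(OC(C)(C)C)cc2)c(O)cc1-c1ccc(OC(C)(C)C)cc1 | intermediate
10 | 3,6-bis(4-tert-butoxyphenyl)-2-hydroxy-1,4-benzoquinone | OC1=C(c2ccc(OC(C)(C)C)cc2)C(=O)C=C(c2ccc(OC(C)(C)C)cc2)C1=O | intermediate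
11 | 2-acetoxy-3,6-bis(4-tert-butoxyphenyl)-1,4-benzoquinone | CC(=O)OC1=C(c2ccc(OC(C)(C)C)cc2)C(=O)C=C(c2ccc(OC(C)(C)C)cc2)C1=O | intermediate
12 | neonambiquinone A, 2-acetoxy-3,6-bis(4-hydroxyphenyl)-1,4-benzoquinone | CC(=O)OC1=C(c2ccc(O)cc2)C(=O)C=C(c2ccc(O)cc2)C1=O | target

**Summary and risks**

Total step count: 8. Longest linear sequence: 8 steps (1 → 12); boronic acid 5 enters at step 4.

Steps most likely to fail:

Step 5. The ring-opened triketone may be cut by hydroxide (retro-Claisen scission of its α-aryl β-diketone unit) faster than its methyl enolate closes onto the hindered, electron-rich aryl ketone. The fallback sets out from 3 and 5 and comes back at 10; it runs the ring transformation on a pyranone without the C3 aryl group and brings that aryl group in afterwards. Monobromide 3 is coupled with 5 (Pd(PPh3)4, K3PO4, dioxane/H2O) to 6-(4-tert-butoxyphenyl)-5-methoxy-2-methyl-4H-pyran-4-one F1. Its ring-opened triketone has an unsubstituted, fully enolised central methylene and is the direct counterpart of the aryl triketones that are known to cyclise, so the same KOH treatment should give 6-(4-tert-butoxyphenyl)-1-methoxybenzene-2,4-diol F2. PhI(OAc)2 in aqueous MeCN should then give 6-(4-tert-butoxyphenyl)-2-hydroxy-1,4-benzoquinone F3. This is brominated without storage at its nucleophilic enol carbon C3 (NBS, CH2Cl2, 0 °C) to 3-bromo-6-(4-tert-butoxyphenyl)-2-hydroxy-1,4-benzoquinone F4. Suzuki coupling of F4 with 5 (PdCl2(dppf), K2CO3, dioxane/H2O) installs the second aryl group and gives 10.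

Step 4. The C6 bromine, a vinylogous acyl bromide, may be lost by hydrolysis under the aqueous base, and coupling at the more hindered C3 bromide may stall or end in protodebromination, so that mixtures result from the one-pot double coupling. The fallback sets out from 3 and comes back at 6; it differentiates the two halogens and couples them in separate operations. Chlorination of 3 at C3 (NCS, TFA cat., MeCN, 50 °C) should give 6-bromo-3-chloro-5-methoxy-2-methyl-4H-pyran-4-one F5. An anhydrous Suzuki coupling with 5 (Pd(PPh3)4, CsF, dioxane, 70 °C) should react at the activated C–Br bond only and give 6-(4-tert-butoxyphenyl)-3-chloro-5-methoxy-2-methyl-4H-pyran-4-one F6. A second coupling with 5 under forcing conditions for chlorides (Pd(OAc)2, SPhos, K3PO4, toluene/H2O, 100 °C), now harmless because no hydrolysable halide is left, gives 6.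

Step 8. The acid may strip or transfer the enol acetate, and the tert-butyl cation may add back to the freed phenol rings. The fallback sets out from 10 and comes back at 12; it moves the acidolysis in front of the acetylation and switches to a fluoride-labile phenol protection. TFA/H2O (95:5), with water now allowed as cation trap, should give 2-hydroxy-3,6-bis(4-hydroxyphenyl)-1,4-benzoquinone F7. TBSCl (2.2 equiv) and imidazole in DMF silylate the two phenols; any silyl group on the acidic enol oxygen is a vinylogous silyl ester and is lost on aqueous work-up. This should give 3,6-bis[4-(tert-butyldimethylsilyloxy)phenyl]-2-hydroxy-1,4-benzoquinone F8. Acetylation as in step 7 gives 2-acetoxy-3,6-bis[4-(tert-butyldimethylsilyloxy)phenyl]-1,4-benzoquinone F9, and HF·pyridine in THF at 0 °C removes the silyl groups under conditions to which the enol acetate should be inert, giving 12.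

**Further compounds**

F1 | step 5 | 6-(4-tert-butoxyphenyl)-5-methoxy-2-methyl-4H-pyran-4-one | Cc1cc(=O)c(OC)c(-c2ccc(OC(C)(C)C)cc2)o1
F2 | step 5 | 6-(4-tert-butoxyphenyl)-1-methoxybenzene-2,4-diol | COc1c(O)cc(O)cc1-c1ccc(OC(C)(C)C)cc1
F3 | step 5 | 6-(4-tert-butoxyphenyl)-2-hydroxy-1,4-benzoquinone | OC1=CC(=O)C=C(c2ccc(OC(C)(C)C)cc2)C1=O
F4 | step 5 | 3-bromo-6-(4-tert-butoxyphenyl)-2-hydroxy-1,4-benzoquinone | OC1=C(Br)C(=O)C=C(c2ccc(OC(C)(C)C)cc2)C1=O
F5 | step 4 | 6-bromo-3-chloro-5-methoxy-2-methyl-4H-pyran-4-one | Cc1oc(Br)c(OC)c(=O)c1Cl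
F6 | step 4 | 6-(4-tert-butoxyphenyl)-3-chloro-5-methoxy-2-methyl-4H-pyran-4-one | Cc1oc(-c2ccc(OC(C)(C)C)cc2)c(OC)c(=O)c1Cl
F7 | step 8 | 2-hydroxy-3,6-bis(4-hydroxyphenyl)-1,4-benzoquinone | OC1=C(c2ccc(O)cc2)C(=O)C=C(c2ccc(O)cc2)C1=O
F8 | step 8 | 3,6-bis[4-(tert-butyldimethylsilyloxy)phenyl]-2-hydroxy-1,4-benzoquinone | OC1=C(c2ccc(O[Si](C)(C)C(C)(C)C)cc2)C(=O)C=C(c2ccc(O[Si](C)(C)C(C)(C)C)cc2)C1=O
F9 | step 8 | 2-acetoxy-3,6-bis[4-(tert-butyldimethylsilyloxy)phenyl]-1,4-benzoquinone | CC(=O)OC1=C(c2ccc(O[Si](C)(C)C(C)(C)C)cc2)C(=O)C=C(c2ccc(O[Si](C)(C)C(C)(C)C)cc2)C1=O
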